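**Retrosynthetic overview**

- Feature: in five-membered ring A (C1–C5), the carbinol C4, the ring-fusion CH C5 and the methyl-bearing quaternary C1 are the carbonyl, α- and β-carbons of 3-methylcyclopent-2-en-1-one, and the C6 carbinol is the anti-aldol partner of C5.
- Key disconnection: C1–C10 and C5–C6 are formed in one flask on that enone by copper-catalysed asymmetric conjugate alkenylation and aldol trapping of the aluminium enolate with 3-bromobut-3-enal. Ring A comes from the enone and is not built.
- Elaboration: O6 silyl ether, protodesilylation to the vinyl group, α-face isopropyl addition at C4, vanillate (phenol as silyl ether) on O6, vinyl to CH2CHO.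
- Last ring: seven-membered ring B is closed at C8–C9 by a Nozaki–Hiyama–Kishi reaction, which also sets the C9 carbinol and leaves the C8=C14 methylene; final desilylation.

Key step: step 3

Remark on numbering: C1 quaternary (CH3 = C15), C2/C3 ring CH2, C4 isopropyl carbinol, C5 ring-fusion CH, C6 ester carbinol, C7 CH2, C8 (=C14H2), C9 free carbinol, C10 CH2. β is the face of C15 and α the face of H5. The target is (1R,4R,5S,6S,9S): trans ring fusion, 4β-OH, 6α-acyloxy, 9α-OH.

Assumption: L is an enantiopure sulfonate-bearing N-aryl imidazolinium salt (precursor of a bidentate carbene–sulfonate ligand). The enantiomer is taken that gives the C1 configuration drawn for 6 and 7; its mirror image would give the antipodal series.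

**Route**

Step 1
Reactants: 1 trimethylsilylacetylene
Product: 2 diisobutyl[1-(trimethylsilyl)ethenyl]aluminium (kept as a stock solution)
Conditions: iBu2AlH (1.0 equiv), hexane/THF, 55 °C, 2 h
Reagents that add atoms: diisobutylaluminium hydride, CC(C)C[AlH]CC(C)C
Why: Hydroalumination of a silylalkyne adds Al–H cis across the triple bond with aluminium on the silicon-bearing carbon, because silicon stabilises the adjacent carbon–metal bond in the four-centre transition state, which gives the geminal silyl/aluminium alkene.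

Step 2
Reactants: 3 3-bromobut-3-en-1-ol
Product: 4 3-bromobut-3-enal
Conditions: DMP (1.2 equiv), CH2Cl2, 0 °C → rt; filtered through a short pad, concentrated cold, used at once
Reagents that add atoms: none
Why: Dess–Martin oxidation of the primary alcohol under neutral non-aqueous conditions stops at the aldehyde and avoids the acid or base that would move the β,γ double bond into conjugation.

Step 3
Reactants: 5 3-methylcyclopent-2-en-1-one; 2 diisobutyl[1-(trimethylsilyl)ethenyl]aluminium; 4 3-bromobut-3-enal
Product: 7 (2S,3S)-2-[(1S)-3-bromo-1-hydroxybut-3-en-1-yl]-3-methyl-3-[1-(trimethylsilyl)ethenyl]cyclopentan-1-one, via aluminium enolate 6 (not isolated)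
Conditions: L (5 mol %) premetallated with Ag2O, Cu(OTf)2 (5 mol %), 2 (1.5 equiv), THF, 0 °C; then 4 (3 equiv), −78 → −40 °C; aq. potassium sodium tartrate
Reagents that add atoms: none
Why: Proposed new method: the alane reduces Cu(OTf)2 to monovalent copper, the carbene-bound copper takes the alkenyl group from aluminium and adds it to C1 of the aluminium-activated enone through a π-complex and a trivalent copper intermediate, and reductive elimination leaves the regiodefined diisobutylaluminium enolate 6 (C4=C5), which then binds the aldehyde and adds through a closed six-membered Zimmerman–Traxler chair. The closest known reactions are the copper–carbene-catalysed enantioselective conjugate addition of silyl-substituted alkenylalanes to 3-substituted cyclopentenones, which stops at the enolate, and the aldol trapping of aluminium or zinc enolates made by conjugate addition; running both in sequence next to a new quaternary carbon is the untested part. No ring is closed: the step forms C1–C10 and C5–C6 on the intact ring A. C1 is set by the chiral carbene ligand, which selects the enone face; C5 is set by the new C1 centre, the aldehyde approaching anti to the bulky 1-silylvinyl group and syn to the small methyl C15; C6 is set by the chair transition state of the ring-locked E enolate, which gives the anti aldol. The step therefore needs enantiofacial control at C1, trans delivery across C1–C5 and anti simple diastereoselection, secured by the ligand, by the size difference between silylvinyl and methyl, and by the fixed enolate geometry; an excess of 4 is used because isobutylaluminium species may reduce part of it.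

Step 4
Reactants: 7 (2S,3S)-2-[(1S)-3-bromo-1-hydroxybut-3-en-1-yl]-3-methyl-3-[1-(trimethylsilyl)ethenyl]cyclopentan-1-one
Product: 8 (2S,3S)-2-[(1S)-3-bromo-1-(triisopropylsilyloxy)but-3-en-1-yl]-3-methyl-3-[1-(trimethylsilyl)ethenyl]cyclopentan-1-one
Conditions: iPr3SiOTf (1.5 equiv), 2,6-lutidine (3 equiv), CH2Cl2, −78 → 0 °C
Reagents that add atoms: triisopropylsilyl trifluoromethanesulfonate, CC(C)[Si](OS(=O)(=O)C(F)(F)F)(C(C)C)C(C)C
Why: Silyl ether formation with a silyl triflate and a hindered pyridine base is fast on the secondary aldol hydroxyl, blocks retro-aldol cleavage and β-elimination, and gives an O6 group that should survive the acid of step 5 and the organometallic of step 6.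

Step 5
Reactants: 8 (2S,3S)-2-[(1S)-3-bromo-1-(triisopropylsilyloxy)but-3-en-1-yl]-3-methyl-3-[1-(trimethylsilyl)ethenyl]cyclopentan-1-one
Product: 9 (2S,3R)-2-[(1S)-3-bromo-1-(triisopropylsilyloxy)but-3-en-1-yl]-3-ethenyl-3-methylcyclopentan-1-one
Conditions: CF3CO2H (10 equiv), CH2Cl2, 0 °C → rt
Reagents that add atoms: none
Why: Protodesilylation of the vinylsilane, known for 1-silylvinyl groups on β-quaternary ketones, proceeds by ipso protonation to a β-silyl-stabilised cation that loses silicon to trifluoroacetate, while the bulky silyl ether, the electron-poor bromoalkene and the slowly enolising C5–H should be untouched; removing silicon here also opens the α face of C4 for step 6.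

Step 6
Reactants: 9 (2S,3R)-2-[(1S)-3-bromo-1-(triisopropylsilyloxy)but-3-en-1-yl]-3-ethenyl-3-methylcyclopentan-1-one
Product: 10 (1R,2S,3R)-2-[(1S)-3-bromo-1-(triisopropylsilyloxy)but-3-en-1-yl]-3-ethenyl-3-methyl-1-(propan-2-yl)cyclopentan-1-ol
Conditions: iPrMgCl (3 equiv), anhydrous CeCl3 (3 equiv), THF, −78 → 0 °C
Reagents that add atoms: isopropylmagnesium chloride, CC(C)[Mg]Cl
Why: Organocerium 1,2-addition to the ketone uses a weakly basic reagent that suppresses enolisation and β-hydride reduction and leaves the alkenyl bromide alone, and it should attack C4 from the α face, anti to the large silyloxyalkyl arm on the adjacent C5, which places isopropyl α and the new hydroxyl β (4R in the target numbering).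

Step 7
Reactants: 10 (1R,2S,3R)-2-[(1S)-3-bromo-1-(triisopropylsilyloxy)but-3-en-1-yl]-3-ethenyl-3-methyl-1-(propan-2-yl)cyclopentan-1-ol
Product: 11 (1R,2S,3R)-2-[(1S)-3-bromo-1-hydroxybut-3-en-1-yl]-3-ethenyl-3-methyl-1-(propan-2-yl)cyclopentan-1-ol
Conditions: TBAF (2 equiv), THF, 0 °C → rt
Reagents that add atoms: none
Why: Fluoride cleavage of the silyl ether, driven by Si–F bond formation, frees O6, and the tertiary alcohol, the vinyl group and the bromoalkene are inert to TBAF in THF at room temperature.

Step 8
Reactants: 12 vanillic acid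
Product: 14 3-methoxy-4-(triisopropylsilyloxy)benzoic acid, via bis-silyl derivative 13 (not isolated)
Conditions: iPr3SiCl (2.3 equiv), imidazole (5 equiv), DMF, rt; then K2CO3, MeOH/H2O, rt; then aq. HCl to pH 3, 0 °C
Reagents that add atoms: triisopropylsilyl chloride, CC(C)[Si](Cl)(C(C)C)C(C)C
Why: Exhaustive silylation followed by mild carbonate cleavage of the far more labile silyl ester is a selective protection that leaves the aryl silyl ether, chosen to survive steps 9 to 12 and to leave with fluoride at the end.

Step 9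
Reactants: 11 (1R,2S,3R)-2-[(1S)-3-bromo-1-hydroxybut-3-en-1-yl]-3-ethenyl-3-methyl-1-(propan-2-yl)cyclopentan-1-ol; 14 3-methoxy-4-(triisopropylsilyloxy)benzoic acid
Product: 15 (1S)-3-bromo-1-[(1S,2R,5R)-2-ethenyl-5-hydroxy-2-methyl-5-(propan-2-yl)cyclopentyl]but-3-en-1-yl 3-methoxy-4-(triisopropylsilyloxy)benzoate
Conditions: DCC (1.5 equiv), DMAP (0.3 equiv), 14 (1.3 equiv), CH2Cl2, rt
Reagents that add atoms: none
Why: Steglich esterification (carbodiimide activation and acyl transfer through the acylpyridinium of DMAP) acylates the secondary C6 hydroxyl, while the tertiary C4 hydroxyl is too hindered to react.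

Step 10
Reactants: 15 (1S)-3-bromo-1-[(1S,2R,5R)-2-ethenyl-5-hydroxy-2-methyl-5-(propan-2-yl)cyclopentyl]but-3-en-1-yl 3-methoxy-4-(triisopropylsilyloxy)benzoate
Product: 17 (1S)-3-bromo-1-[(1S,2R,5R)-2-hydroxy-5-(2-hydroxyethyl)-5-methyl-2-(propan-2-yl)cyclopentyl]but-3-en-1-yl 3-methoxy-4-(triisopropylsilyloxy)benzoate, via alkylborane 16 (not isolated)
Conditions: 9-BBN (3 equiv), THF, 0 °C → rt; then NaBO3·4H2O, THF/H2O, rt
Reagents that add atoms: 9-borabicyclo[3.3.1]nonane, B1C2CCCC1CCC2 (boron of 16); sodium perborate, [Na+].[O-]OB=O (oxygen of the new hydroxyl)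
Why: Anti-Markovnikov hydroboration–oxidation with a bulky dialkylborane should take the monosubstituted vinyl group at its terminal carbon much faster than the halogen-deactivated bromoalkene, and perborate oxidises the C–B bond under conditions mild enough for the aryl ester and the aryl silyl ether.

Step 11
Reactants: 17 (1S)-3-bromo-1-[(1S,2R,5R)-2-hydroxy-5-(2-hydroxyethyl)-5-methyl-2-(propan-2-yl)cyclopentyl]but-3-en-1-yl 3-methoxy-4-(triisopropylsilyloxy)benzoate
Product: 18 (1S)-3-bromo-1-[(1S,2R,5R)-2-hydroxy-5-methyl-5-(2-oxoethyl)-2-(propan-2-yl)cyclopentyl]but-3-en-1-yl 3-methoxy-4-(triisopropylsilyloxy)benzoate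
Conditions: DMP (1.5 equiv), CH2Cl2, 0 °C → rt
Reagents that add atoms: none
Why: Dess–Martin oxidation converts the primary alcohol into the aldehyde and cannot oxidise the tertiary C4 hydroxyl, which is β while the side chain on C1 is α, so that no lactol can form.

Step 12
Reactants: 18 (1S)-3-bromo-1-[(1S,2R,5R)-2-hydroxy-5-methyl-5-(2-oxoethyl)-2-(propan-2-yl)cyclopentyl]but-3-en-1-yl 3-methoxy-4-(triisopropylsilyloxy)benzoate
Product: 19 (3R,3aS,4S,7S,8aR)-3,7-dihydroxy-8a-methyl-6-methylidene-3-(propan-2-yl)decahydroazulen-4-yl 3-methoxy-4-(triisopropylsilyloxy)benzoate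
Conditions: CrCl2 (8 equiv), NiCl2 (2 mol %), degassed DMSO, rt, 0.005 M
Reagents that add atoms: none
Why: In the intramolecular Nozaki–Hiyama–Kishi reaction zerovalent nickel inserts into the C8–Br bond, the alkenyl group passes to trivalent chromium and adds only to the aldehyde (7-exo-trig, closing ring B trans-fused to ring A) in the presence of the ester and the free hydroxyl, and the chromium-bound oxygen should sit pseudo-equatorial in the chair-like transition state, away from the axial β-methyl C15 that is 1,3 to C9, which gives the 9α (9S) alcohol.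

Step 13
Reactants: 19 (3R,3aS,4S,7S,8aR)-3,7-dihydroxy-8a-methyl-6-methylidene-3-(propan-2-yl)decahydroazulen-4-yl 3-methoxy-4-(triisopropylsilyloxy)benzoate
Product: 20 (3R,3aS,4S,7S,8aR)-3,7-dihydroxy-8a-methyl-6-methylidene-3-(propan-2-yl)decahydroazulen-4-yl 4-hydroxy-3-methoxybenzoate
Conditions: TBAF (1.2 equiv), AcOH (1.2 equiv), THF, 0 °C
Reagents that add atoms: none
Why: Fluoride cleavage of the aryl silyl ether, buffered with acetic acid so that the phenoxide is protonated at once and the C6 ester neither migrates nor hydrolyses, releases the phenol and should give the target.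

**Compound list**

1 | trimethylsilylacetylene | C#C[Si](C)(C)C | starting material
2 | diisobutyl[1-(trimethylsilyl)ethenyl]aluminium | C=C([Si](C)(C)C)[Al](CC(C)C)CC(C)C | intermediate
3 | 3-bromobut-3-en-1-ol | C=C(Br)CCO | starting material
4 | 3-bromobut-3-enal | C=C(Br)CC=O | intermediate
5 | 3-methylcyclopent-2-en-1-one | CC1=CC(=O)CC1 | starting material
6 | diisobutyl{[(3S)-3-methyl-3-[1-(trimethylsilyl)ethenyl]cyclopent-1-en-1-yl]oxy}aluminium (aluminium enolate, C4=C5) | C=C([Si](C)(C)C)[C@@]1(C)CCC(O[Al](CC(C)C)CC(C)C)=C1 | intermediate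
7 | (2S,3S)-2-[(1S)-3-bromo-1-hydroxybut-3-en-1-yl]-3-methyl-3-[1-(trimethylsilyl)ethenyl]cyclopentan-1-one | C=C(Br)C[C@H](O)[C@@H]1[C@](C)(CCC1=O)C(=C)[Si](C)(C)C | intermediate
8 | (2S,3S)-2-[(1S)-3-bromo-1-(triisopropylsilyloxy)but-3-en-1-yl]-3-methyl-3-[1-(trimethylsilyl)ethenyl]cyclopentan-1-one | C=C(Br)C[C@H](O[Si](C(C)C)(C(C)C)C(C)C)[C@@H]1[C@](C)(CCC1=O)C(=C)[Si](C)(C)C | intermediate
9 | (2S,3R)-2-[(1S)-3-bromo-1-(triisopropylsilyloxy)but-3-en-1-yl]-3-ethenyl-3-methylcyclopentan-1-one | C=C(Br)C[C@H](O[Si](C(C)C)(C(C)C)C(C)C)[C@@H]1[C@](C)(CCC1=O)C=C | intermediate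
10 | (1R,2S,3R)-2-[(1S)-3-bromo-1-(triisopropylsilyloxy)but-3-en-1-yl]-3-ethenyl-3-methyl-1-(propan-2-yl)cyclopentan-1-ol | C=C(Br)C[C@H](O[Si](C(C)C)(C(C)C)C(C)C)[C@@H]1[C@](C)(CC[C@@]1(O)C(C)C)C=C | intermediate
11 | (1R,2S,3R)-2-[(1S)-3-bromo-1-hydroxybut-3-en-1-yl]-3-ethenyl-3-methyl-1-(propan-2-yl)cyclopentan-1-ol | C=C(Br)C[C@H](O)[C@@H]1[C@](C)(CC[C@@]1(O)C(C)C)C=C | intermediate
12 | vanillic acid (4-hydroxy-3-methoxybenzoic acid) | COc1cc(C(=O)O)ccc1O | starting material
13 | triisopropylsilyl 3-methoxy-4-(triisopropylsilyloxy)benzoate | COc1cc(C(=O)O[Si](C(C)C)(C(C)C)C(C)C)ccc1O[Si](C(C)C)(C(C)C)C(C)C | intermediate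
14 | 3-methoxy-4-(triisopropylsilyloxy)benzoic acid | COc1cc(C(=O)O)ccc1O[Si](C(C)C)(C(C)C)C(C)C | intermediate
15 | (1S)-3-bromo-1-[(1S,2R,5R)-2-ethenyl-5-hydroxy-2-methyl-5-(propan-2-yl)cyclopentyl]but-3-en-1-yl 3-methoxy-4-(triisopropylsilyloxy)benzoate | C=C(Br)C[C@H](OC(=O)c1ccc(O[Si](C(C)C)(C(C)C)C(C)C)c(OC)c1)[C@@H]2[C@](C)(CC[C@@]2(O)C(C)C)C=C | intermediate
16 | B-alkyl-9-borabicyclo[3.3.1]nonane from 15 (boron on the terminal carbon C9) | C=C(Br)C[C@H](OC(=O)c1ccc(O[Si](C(C)C)(C(C)C)C(C)C)c(OC)c1)[C@@H]2[C@](C)(CC[C@@]2(O)C(C)C)CCB3C4CCCC3CCC4 | intermediate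
17 | (1S)-3-bromo-1-[(1S,2R,5R)-2-hydroxy-5-(2-hydroxyethyl)-5-methyl-2-(propan-2-yl)cyclopentyl]but-3-en-1-yl 3-methoxy-4-(triisopropylsilyloxy)benzoate | C=C(Br)C[C@H](OC(=O)c1ccc(O[Si](C(C)C)(C(C)C)C(C)C)c(OC)c1)[C@@H]2[C@](C)(CC[C@@]2(O)C(C)C)CCO | intermediate
18 | (1S)-3-bromo-1-[(1S,2R,5R)-2-hydroxy-5-methyl-5-(2-oxoethyl)-2-(propan-2-yl)cyclopentyl]but-3-en-1-yl 3-methoxy-4-(triisopropylsilyloxy)benzoate | C=C(Br)C[C@H](OC(=O)c1ccc(O[Si](C(C)C)(C(C)C)C(C)C)c(OC)c1)[C@@H]2[C@](C)(CC[C@@]2(O)C(C)C)CC=O | intermediate
19 | (3R,3aS,4S,7S,8aR)-3,7-dihydroxy-8a-methyl-6-methylidene-3-(propan-2-yl)decahydroazulen-4-yl 3-methoxy-4-(triisopropylsilyloxy)benzoate | C=C1C[C@H](OC(=O)c2ccc(O[Si](C(C)C)(C(C)C)C(C)C)c(OC)c2)[C@@H]3[C@](C)(CC[C@@]3(O)C(C)C)C[C@@H]1O | intermediate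
20 | (3R,3aS,4S,7S,8aR)-3,7-dihydroxy-8a-methyl-6-methylidene-3-(propan-2-yl)decahydroazulen-4-yl 4-hydroxy-3-methoxybenzoate | C=C1C[C@H](OC(=O)c2ccc(O)c(OC)c2)[C@@H]2[C@](C)(CC[C@@]2(O)C(C)C)C[C@@H]1O | target

**Step count**

Total: 13 steps. Longest linear sequence: 11 steps (step 1, then steps 3 to 7 and 9 to 13; steps 2 and 8 are side branches).

**Steps most likely to fail**

1. Step 3 (Proposed new method). The hindered aluminium enolate may add too slowly to the aldehyde, isobutylaluminium species may reduce or enolise the sensitive β,γ-unsaturated aldehyde, or the diastereoselection in the aldol stage may be poor. The fallback separates the two events with known chemistry and sets out from 5 and 2. The conjugate addition is run alone with the same catalyst and enolate 6 is quenched with Me3SiOTf to give the isolable trimethylsilyl enol ether F1, which keeps the C4=C5 regiochemistry. MeLi (THF, 0 °C) would convert it into the lithium enolate F2, which is cooled to −78 °C and treated with 4; the ring-locked E lithium enolate should again react through a closed chair and give the anti aldol on the face away from the silylvinyl group. The route is rejoined at 7.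

2. Step 6. Enolisation or β-hydride reduction may win over addition at the hindered ketone, or the reagent may attack the β face and give the C4 epimer, which cannot be corrected later. The fallback delivers oxygen instead of carbon in the stereo-determining event and sets out from 9. KN(SiMe3)2 and PhNTf2 (THF, −78 °C) would deprotonate the unhindered C3 methylene and give the enol triflate F3. Fe(acac)3-catalysed coupling with iPrMgCl at −30 °C, where the triflate is expected to react ahead of the bromoalkene, would give the isopropylcyclopentene F4. TBAF would free the C6 hydroxyl to give the homoallylic alcohol F5. VO(acac)2/tBuOOH epoxidation, directed by that hydroxyl on the β-oriented arm, should place oxygen on the β face of C3=C4 and give the β-epoxide F6. LiEt3BH would open the epoxide at the secondary C3 and leave the 4β tertiary alcohol. The route is rejoined at 11.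

3. Step 12. The ring closure may show poor facial selectivity at C9 and give much of the 9β alcohol. The fallback replaces substrate control by reagent control and sets out from 18. The closure is run as in step 12, and the crude carbinol mixture, which contains the 9β-epimer F7, is oxidised with DMP to the cross-conjugated enone F8. Corey–Bakshi–Shibata reduction ((R)-2-methyl-CBS-oxazaborolidine, catecholborane, toluene, −78 °C) should then give the 9S alcohol, with the alkenyl side of the ketone acting as the large group. The route is rejoined at 19.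

**Further compounds**

F1 | step 3 | trimethyl{[(3S)-3-methyl-3-[1-(trimethylsilyl)ethenyl]cyclopent-1-en-1-yl]oxy}silane | C=C([Si](C)(C)C)[C@@]1(C)CCC(O[Si](C)(C)C)=C1
F2 | step 3 | lithium (3S)-3-methyl-3-[1-(trimethylsilyl)ethenyl]cyclopent-1-en-1-olate | C=C([Si](C)(C)C)[C@@]1(C)CCC(O[Li])=C1
F3 | step 6 | enol triflate of 9 (C3=C4, triflate on C4) | C=C(Br)C[C@H](O[Si](C(C)C)(C(C)C)C(C)C)[C@@H]1[C@](C)(CC=C1OS(=O)(=O)C(F)(F)F)C=C
F4 | step 6 | isopropylcyclopentene from F3 (C3=C4, isopropyl on C4, O6 triisopropylsilyl ether) | C=C(Br)C[C@H](O[Si](C(C)C)(C(C)C)C(C)C)[C@@H]1[C@](C)(CC=C1C(C)C)C=C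
F5 | step 6 | homoallylic alcohol from F4 (free C6 hydroxyl) | C=C(Br)C[C@H](O)[C@@H]1[C@](C)(CC=C1C(C)C)C=C
F6 | step 6 | 3β,4β-epoxide of F5 | C=C(Br)C[C@H](O)[C@@H]1[C@](C)(C[C@@H]2O[C@]12C(C)C)C=C
F7 | step 12 | 9β-epimer of 19 | C=C1C[C@H](OC(=O)c2ccc(O[Si](C(C)C)(C(C)C)C(C)C)c(OC)c2)[C@@H]3[C@](C)(CC[C@@]3(O)C(C)C)C[C@H]1O
F8 | step 12 | C9 ketone of 19 (8(14)-en-9-one) | C=C1C[C@H](OC(=O)c2ccc(O[Si](C(C)C)(C(C)C)C(C)C)c(OC)c2)[C@@H]3[C@](C)(CC[C@@]3(O)C(C)C)CC1=O
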